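**Plan**

- Retrosynthesis (numbering below): the acetates and the C13 ketone are cut first, then C6–C7 of the oxonane (ketone–aldehyde pinacol), then in one operation O–C3 of the oxepane and O–C9 of the oxolane, then C8=C9 (cross-metathesis), C2–C3 (vinyllithium on a lactone) and finally C1–C14 and C10–C11 of ring A (tethered Diels–Alder).
- Enabling feature: C3 is a methyl-bearing, fully substituted ether carbon next to oxygenated C4, and the oxolane carbon C9 lies β to the C7 carbinol carbon. Oxepane and oxolane therefore unfold to a C3–C4 epoxide and a C9=C8–C7 enone on ring A, with O16 and O2 as nucleophiles.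
- Forward: ring A and a δ-lactone arise together by a maleate-tethered intramolecular Diels–Alder reaction; a (Z)-vinyllithium opens the lactone, the alkene is epoxidised and the enone attached; acid closes oxepane and oxolane; SmI2 closes the oxonane last.
- Stereochemistry: C15 from (R)-3-bromo-2-methylpropan-1-ol; C1, C10, C14 from the endo tethered cycloaddition under 1,3-allylic strain control by C15; C2 from a CBS reduction; C3/C4 from hydroxyl-directed epoxidation of a Z alkene (C3 inverted in the key step); C9 by equilibration; C6/C7 in the pinacol closure.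

Key step: step 18

Numbering: ring A = C1, C14, C13 (C=O), C12, C11 (Me), C10; oxolane = C1, C2, O, C9, C10; oxonane = O, C2, C3 (Me), C4 (OAc), C5, C6 (OAc), C7 (Me, OH), C8, C9; oxepane = C1, C2, C3, O, C16, C15 (Me), C14.

Remarks on the chemistry:
- Compounds 1, 20 and 22 are taken as catalogue items.
- The C13 carbinol configuration drawn for 14–39 is the one expected from hydride attack anti to the C14 branch; it is erased in step 24, so either epimer serves.
- Ring A is carried as a 13-O-TIPS allylic ether (masked enone) and O6 as a TBDPS ether through the key step.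

Step 1
Reactants: 1 (R)-3-bromo-2-methylpropan-1-ol
Product: 2 (R)-(3-bromo-2-methylpropoxy)(tert-butyl)dimethylsilane
Conditions: TBSCl, imidazole, CH2Cl2, 0 °C → rt
Reagents that add atoms: tert-butyldimethylsilyl chloride, C[Si](C)(Cl)C(C)(C)C
Why: Standard silyl ether formation on a primary alcohol, which leaves the bromide and the future C15 stereocentre untouched.

Step 2
Reactants: 2 (R)-(3-bromo-2-methylpropoxy)(tert-butyl)dimethylsilane + 3 (E)-but-2-enal
Product: 5 (2E,6S)-7-(tert-butyldimethylsilyloxy)-6-methylhept-2-en-4-ol (both C4 epimers), via Grignard reagent 4 (not isolated)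
Conditions: Mg, THF, 40 °C; then 3, −78 → 0 °C; H2O
Reagents that add atoms: none
Why: Grignard formation from the primary bromide and 1,2-addition to the enal join C14 to C13, and the new carbinol centre is of no consequence because it is oxidised in the next step.

Step 3
Reactants: 5 (2E,6S)-7-(tert-butyldimethylsilyloxy)-6-methylhept-2-en-4-ol
Product: 6 (2E,6S)-7-(tert-butyldimethylsilyloxy)-6-methylhept-2-en-4-one
Conditions: MnO2, CH2Cl2, rt
Reagents that add atoms: none
Why: MnO2 oxidation of a secondary allylic alcohol gives the (E)-enone without touching the silyl ether or the stereocentre.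

Step 4
Reactants: 6 (2E,6S)-7-(tert-butyldimethylsilyloxy)-6-methylhept-2-en-4-one
Product: 7 (2E,6S)-7-hydroxy-6-methylhept-2-en-4-one
Conditions: HF·pyridine, THF, 0 °C
Reagents that add atoms: none
Why: Fluoride cleavage of the primary TBS ether frees the C16 hydroxyl that is to carry the dienophile, under conditions too mild to isomerise the enone.

Step 5
Reactants: 7 (2E,6S)-7-hydroxy-6-methylhept-2-en-4-one + 8 maleic anhydride
Product: 9 (2Z)-4-{[(2S,5E)-2-methyl-4-oxohept-5-en-1-yl]oxy}-4-oxobut-2-enoic acid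
Conditions: Et3N, DMAP (cat.), CH2Cl2, 0 °C → rt; dilute HCl work-up
Reagents that add atoms: none
Why: Ring-opening acylation of the anhydride by the primary alcohol keeps the Z geometry of the dienophile and leaves the second carboxyl as a free acid, which later tells C9 from C2.

Step 6
Reactants: 9 (2Z)-4-{[(2S,5E)-2-methyl-4-oxohept-5-en-1-yl]oxy}-4-oxobut-2-enoic acid
Product: 11 bis-silyl cycloadduct (ring A 13-OTBS enol ether C12=C13; δ-lactone C2(=O)–O–C16 cis-fused at C1–C14; 9-CO2TBS; H1/H10/H11/H14 all cis), via bis-silyl triene 10 (not isolated)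
Conditions: TBSOTf, Et3N, toluene, 0 °C → rt; then BHT, 110 °C; used crude
Reagents that add atoms: tert-butyldimethylsilyl triflate, CC(C)(C)[Si](C)(C)OS(=O)(=O)C(F)(F)F
Why: Soft enolisation gives the (Z)-2-silyloxydiene (and the silyl ester), and the maleate-tethered intramolecular Diels–Alder reaction through the endo transition state should give the cis-fused δ-lactone with the C1, C10, C14 and C11 substituents all cis, because the tether can reach only the diene face on which C16 sits when the C15 hydrogen eclipses the silyloxy-bearing double bond (1,3-allylic strain), so that C15 controls C14, C1 and C10.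

Step 7
Reactants: 11 bis-silyl cycloadduct
Product: 13 enone lactone acid (ring A C13=O and C11=C12; δ-lactone C2(=O)–O–C16; 9-CO2H cis to C2), via enone silyl ester 12 (not isolated)
Conditions: Pd(OAc)2 (1.1 equiv), MeCN–DMSO, 40 °C; aqueous work-up (pH 4)
Reagents that add atoms: none
Why: Saegusa–Ito oxidation of the silyl enol ether places the double bond at C11=C12 (the only β-hydrogen is on C11) and removes the C11 stereocentre, while the labile silyl ester is hydrolysed on work-up.

Step 8
Reactants: 13 enone lactone acid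
Product: 14 allylic alcohol lactone acid (13-OH cis to the C14 branch)
Conditions: NaBH4, CeCl3·7H2O, MeOH, −78 °C
Reagents that add atoms: none
Why: Luche reduction delivers hydride 1,2 to the enone from the face anti to the C14 branch and so masks ring A against the organolithium, borane and SmI2 steps, the lactone and carboxylate being inert at this temperature.

Step 9
Reactants: 14 allylic alcohol lactone acid
Product: 16 13-O-TIPS lactone acid, via bis-TIPS derivative 15 (not isolated)
Conditions: TIPSOTf, 2,6-lutidine, CH2Cl2, −78 → 0 °C; then THF–H2O–AcOH, rt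
Reagents that add atoms: triisopropylsilyl triflate, CC(C)[Si](OS(=O)(=O)C(F)(F)F)(C(C)C)C(C)C
Why: Silyl triflate silylation of the hindered allylic alcohol gives an acid-stable TIPS ether, and the co-formed silyl ester is cleaved selectively by mild aqueous acid.

Step 10
Reactants: 16 13-O-TIPS lactone acid
Product: 18 13-O-TIPS lactone C9 aldehyde, via acid chloride 17 (not isolated)
Conditions: (COCl)2, DMF (cat.), CH2Cl2, 0 °C; then LiAlH(OtBu)3, THF, −78 °C
Reagents that add atoms: none
Why: Reduction of the acid chloride with the hindered hydride stops at the aldehyde and avoids a C9 alkoxide that would translactonise onto C2, the δ-lactone and silyl ether being inert at −78 °C.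

Step 11
Reactants: 18 13-O-TIPS lactone C9 aldehyde
Product: 19 13-O-TIPS lactone bearing a C10 vinyl group (C8=C9)
Conditions: Ph3PCH3Br, KN(SiMe3)2, THF, 0 °C; then 18, −78 → 0 °C
Reagents that add atoms: methyltriphenylphosphonium bromide, C[P+](c1ccccc1)(c1ccccc1)c1ccccc1.[Br-]
Why: Wittig methylenation at low temperature turns C9 into a vinyl group, a masked enone arm that survives the next three steps, without epimerising C10 or attacking the lactone.

Step 12
Reactants: 20 3-(tert-butyldiphenylsilyloxy)propan-1-ol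
Product: 21 3-(tert-butyldiphenylsilyloxy)propanal
Conditions: TEMPO (cat.), PhI(OAc)2, CH2Cl2, rt
Reagents that add atoms: none
Why: Nitroxyl-catalysed oxidation of the primary alcohol stops at the aldehyde and is too mild to cause β-elimination of the silyloxy group.

Step 13
Reactants: 21 3-(tert-butyldiphenylsilyloxy)propanal + 22 ethyltriphenylphosphonium iodide
Product: 26 (Z)-tert-butyl[(4-iodopent-3-en-1-yl)oxy]diphenylsilane, via ethylidene ylide 23 (not isolated), via iodoethylphosphonium iodide 24 (not isolated), via iodoethylidene ylide 25 (not isolated)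
Conditions: n-BuLi, THF, 0 °C; I2, −78 °C; NaN(SiMe3)2, −20 °C; then 21, −78 °C → rt
Reagents that add atoms: iodine, II
Why: The Stork–Zhao olefination with the α-iodo ylide gives the 2-iodoalkene with iodine cis to the chain, the geometry needed for a C3–C4 epoxide with C2 and C5 cis.

Step 14
Reactants: 19 13-O-TIPS vinyl lactone + 26 (Z)-tert-butyl[(4-iodopent-3-en-1-yl)oxy]diphenylsilane
Product: 28 hydroxy (Z)-enone (C2 ketone; C3(Me)=C4; 6-OTBDPS; free 16-OH; 13-OTIPS; C10 vinyl), via vinyllithium 27 (not isolated)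
Conditions: 26, t-BuLi (2 equiv), Et2O, −78 °C; then 19, THF, −78 °C; H2O
Reagents that add atoms: none
Why: Iodine–lithium exchange proceeds with retention of alkene geometry and the vinyllithium adds once to the δ-lactone (the lithium hemiketal persists until work-up), which forms the C2–C3 bond and frees the C16 hydroxyl.

Step 15
Reactants: 28 hydroxy (Z)-enone
Product: 29 (2R)-allylic alcohol diol (2-OH and 16-OH free)
Conditions: 2-methyl-CBS-oxazaborolidine as a single enantiomer, catecholborane, toluene, −78 °C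
Reagents that add atoms: none
Why: Corey–Bakshi–Shibata reduction with the α-methyl alkenyl group as the large substituent sets C2 under reagent control (the catalyst enantiomer that furnishes the 2R alcohol is the one used), and catecholborane spares the vinyl group.

Step 16
Reactants: 29 (2R)-allylic alcohol diol
Product: 30 erythro epoxy diol (C3–C4 epoxide with C2 and C5 cis on the oxirane)
Conditions: VO(acac)2 (cat.), t-BuOOH, CH2Cl2, 0 °C
Reagents that add atoms: tert-butyl hydroperoxide, CC(C)(C)OO
Why: Hydroxyl-directed vanadium-catalysed epoxidation acts only on the allylic C3=C4 bond and should favour the erythro epoxy alcohol, because 1,2-allylic strain between the C3 methyl and the ring A substituent of C2 outweighs the 1,3-strain of the cis C5 methylene at the small O–C–C=C dihedral angle of the vanadate transition state, so that C2 sets C3 and C4.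

Step 17
Reactants: 30 erythro epoxy diol + 31 but-3-en-2-one
Product: 32 epoxy diol (E)-enone (C3–C4 epoxide; free 2-OH and 16-OH; C9=C8–C7(=O)CH3 on C10; 6-OTBDPS; 13-OTIPS)
Conditions: second-generation Hoveyda–Grubbs catalyst RuCl2(H2IMes)(=CH-C6H4-2-OiPr) (5 mol%), 31 (excess), CH2Cl2, 40 °C
Reagents that add atoms: none
Why: Olefin cross-metathesis of the monosubstituted C9 vinyl group with the electron-poor partner gives the (E)-enone, the trisubstituted ring alkene being inert and free hydroxyls and the epoxide being tolerated by the ruthenium carbene.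

Step 18
Reactants: 32 epoxy diol (E)-enone
Product: 34 ring A–oxolane–oxepane tricycle (4-OH; C9 acetonyl arm; 6-OTBDPS; 13-OTIPS), via oxepane enone 33 (not isolated)
Conditions: (±)-camphor-10-sulfonic acid (0.1 equiv), CH2Cl2, 0 °C → rt
Reagents that add atoms: none
Why: CSA protonates the epoxide and the C16 hydroxyl attacks the tertiary, methyl-bearing C3 from the rear (7-exo-tet) to close the oxepane and set free the C4 carbinol, after which the C2 hydroxyl adds to C9 of the acid-activated (E)-enone (5-exo-trig) to close the oxolane. Both events are known reaction types, the acid-promoted epoxy alcohol cyclisation at the more substituted carbon and the intramolecular oxa-Michael addition, run here in one flask. C3 is set by the epoxide configuration through inversion and C4 keeps its C–O bond, so both follow from step 16. C9 is set under thermodynamic control because the conjugate addition is reversible in acid, and the 2,5-cis oxolane that places C3 and C8 on the convex face of the cis-fused ring A/oxolane bicycle should be the stable isomer. The step needs attack of O16 at C3 and not at C4, and no interference from O2 or O6: C3 is both the cation-stabilising carbon and the exo terminus (attack at C4 would need an eight-membered ring), O2 could reach the epoxide only through a three-membered ring, and O6 is kept as a bulky, weakly nucleophilic TBDPS ether because a benzyl-type ether could open C3 in a five-membered mode. The all-cis ring A from step 6 holds the C14 and C1 side chains on one face, so that O16 lies over C3 and O2 over C9.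

Step 19
Reactants: 34 ring A–oxolane–oxepane tricycle
Product: 35 tricyclic 4,6-diol methyl ketone (13-OTIPS)
Conditions: Bu4NF, AcOH, THF, 0 °C → rt
Reagents that add atoms: none
Why: Buffered fluoride removes the primary TBDPS ether much faster than the hindered secondary TIPS ether, and the acetic acid keeps the β-alkoxy ketone from retro-Michael opening.

Step 20
Reactants: 35 tricyclic 4,6-diol methyl ketone
Product: 36 tricyclic keto aldehyde (4-OH; C6 aldehyde; C7 methyl ketone; 13-OTIPS)
Conditions: TEMPO (cat.), PhI(OAc)2, CH2Cl2, rt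
Reagents that add atoms: none
Why: Nitroxyl-catalysed oxidation takes the primary C6 alcohol selectively in the presence of the hindered secondary C4 alcohol and gives the β-hydroxy aldehyde without over-oxidation.

Step 21
Reactants: 36 tricyclic keto aldehyde
Product: 37 tetracyclic 4,6,7-triol (oxonane closed; 13-OTIPS)
Conditions: SmI2 (4 equiv), THF, −78 °C → rt, high dilution
Reagents that add atoms: none
Why: SmI2-promoted intramolecular ketone–aldehyde pinacol coupling closes the nine-membered ring at C6–C7, the aldehyde ketyl adding to the samarium-bound ketone in a chelate that also holds the C4 alkoxide, with the ring spanning the convex face of the oxolane and the C7 methyl turned outward, which should give the 6,7-trans diol with O6 anti to O4 (6S,7S), although this facial control is the main uncertainty of the route.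

Step 22
Reactants: 37 tetracyclic 4,6,7-triol
Product: 38 4,6-diacetate 7-ol (13-OTIPS)
Conditions: Ac2O, pyridine, DMAP (cat.), CH2Cl2, rt
Reagents that add atoms: acetic anhydride, CC(=O)OC(C)=O
Why: DMAP-catalysed acyl transfer esterifies the two secondary alcohols and leaves the tertiary C7 hydroxyl free for steric reasons.

Step 23
Reactants: 38 4,6-diacetate 7-ol
Product: 39 4,6-diacetate 7,13-diol
Conditions: HF·pyridine, pyridine, THF, 0 °C → rt
Reagents that add atoms: none
Why: Buffered HF·pyridine cleaves the allylic TIPS ether under conditions that neither hydrolyse nor migrate the acetates.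

Step 24
Reactants: 39 4,6-diacetate 7,13-diol
Product: 40 target compound CNP0212231.3
Conditions: Dess–Martin periodinane, NaHCO3, CH2Cl2, 0 °C → rt
Reagents that add atoms: none
Why: Dess–Martin oxidation of the only secondary (allylic) alcohol regenerates the ring A enone, the tertiary alcohol and the acetates being inert, and C14 is not exposed to base.

**Compound list**

1 | (R)-3-bromo-2-methylpropan-1-ol | BrC[C@H](C)CO | starting material
2 | (R)-(3-bromo-2-methylpropoxy)(tert-butyl)dimethylsilane | BrC[C@H](C)CO[Si](C)(C)C(C)(C)C | intermediate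
3 | (E)-but-2-enal (crotonaldehyde) | C/C=C/C=O | starting material
4 | Grignard reagent of 2, [(R)-3-(tert-butyldimethylsilyloxy)-2-methylpropyl]magnesium bromide | Br[Mg]C[C@H](C)CO[Si](C)(C)C(C)(C)C | intermediate
5 | (2E,6S)-7-(tert-butyldimethylsilyloxy)-6-methylhept-2-en-4-ol (C4 epimers) | C/C=C/C(O)C[C@H](C)CO[Si](C)(C)C(C)(C)C | intermediate
6 | (2E,6S)-7-(tert-butyldimethylsilyloxy)-6-methylhept-2-en-4-one | C/C=C/C(=O)C[C@H](C)CO[Si](C)(C)C(C)(C)C | intermediate
7 | (2E,6S)-7-hydroxy-6-methylhept-2-en-4-one | C/C=C/C(=O)C[C@H](C)CO | intermediate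
8 | maleic anhydride | O=C1OC(=O)C=C1 | starting material
9 | (2Z)-4-{[(2S,5E)-2-methyl-4-oxohept-5-en-1-yl]oxy}-4-oxobut-2-enoic acid | C/C=C/C(=O)C[C@H](C)COC(=O)/C=C\C(=O)O | intermediate
10 | bis-silyl triene: TBS ester of 9 with (Z)-C13=C14 TBS dienol ether, C11=C12 E | C/C=C/C(O[Si](C)(C)C(C)(C)C)=C/[C@H](C)COC(=O)/C=C\C(=O)O[Si](C)(C)C(C)(C)C | intermediate
11 | bis-silyl cycloadduct: ring A 13-OTBS enol ether (C12=C13), cis-fused δ-lactone C2(=O)–O–C16, 9-CO2TBS, 11-Me, all-cis | C[C@@H]1COC(=O)[C@@H]2[C@H]1C(O[Si](C)(C)C(C)(C)C)=C[C@H](C)[C@@H]2C(=O)O[Si](C)(C)C(C)(C)C | intermediate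
12 | enone silyl ester (ring A C13=O, C11=C12; 9-CO2TBS) | C[C@@H]1COC(=O)[C@@H]2[C@H]1C(=O)C=C(C)[C@@H]2C(=O)O[Si](C)(C)C(C)(C)C | intermediate
13 | enone lactone acid (ring A C13=O, C11=C12; δ-lactone; 9-CO2H) | C[C@@H]1COC(=O)[C@@H]2[C@H]1C(=O)C=C(C)[C@@H]2C(=O)O | intermediate
14 | allylic alcohol lactone acid (13-OH cis to C14 branch) | C[C@@H]1COC(=O)[C@@H]2[C@H]1[C@H](O)C=C(C)[C@@H]2C(=O)O | intermediate
15 | bis-TIPS derivative (13-OTIPS ether, 9-CO2TIPS) | C[C@@H]1COC(=O)[C@@H]2[C@H]1[C@H](O[Si](C(C)C)(C(C)C)C(C)C)C=C(C)[C@@H]2C(=O)O[Si](C(C)C)(C(C)C)C(C)C | intermediate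
16 | 13-O-TIPS lactone acid | C[C@@H]1COC(=O)[C@@H]2[C@H]1[C@H](O[Si](C(C)C)(C(C)C)C(C)C)C=C(C)[C@@H]2C(=O)O | intermediate
17 | acid chloride of 16 | C[C@@H]1COC(=O)[C@@H]2[C@H]1[C@H](O[Si](C(C)C)(C(C)C)C(C)C)C=C(C)[C@@H]2C(=O)Cl | intermediate
18 | 13-O-TIPS lactone C9 aldehyde | C[C@@H]1COC(=O)[C@@H]2[C@H]1[C@H](O[Si](C(C)C)(C(C)C)C(C)C)C=C(C)[C@@H]2C=O | intermediate
19 | 13-O-TIPS lactone with C10 vinyl group | C[C@@H]1COC(=O)[C@@H]2[C@H]1[C@H](O[Si](C(C)C)(C(C)C)C(C)C)C=C(C)[C@@H]2C=C | intermediate
20 | 3-(tert-butyldiphenylsilyloxy)propan-1-ol | OCCCO[Si](c1ccccc1)(c1ccccc1)C(C)(C)C | starting material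
21 | 3-(tert-butyldiphenylsilyloxy)propanal | O=CCCO[Si](c1ccccc1)(c1ccccc1)C(C)(C)C | intermediate
22 | ethyltriphenylphosphonium iodide | CC[P+](c1ccccc1)(c1ccccc1)c1ccccc1.[I-] | starting material
23 | ethylidenetriphenylphosphorane | CC=P(c1ccccc1)(c1ccccc1)c1ccccc1 | intermediate
24 | (1-iodoethyl)triphenylphosphonium iodide | CC(I)[P+](c1ccccc1)(c1ccccc1)c1ccccc1.[I-] | intermediate
25 | (1-iodoethylidene)triphenylphosphorane | CC(I)=P(c1ccccc1)(c1ccccc1)c1ccccc1 | intermediate
26 | (Z)-tert-butyl[(4-iodopent-3-en-1-yl)oxy]diphenylsilane | C/C(I)=C/CCO[Si](c1ccccc1)(c1ccccc1)C(C)(C)C | intermediate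
27 | vinyllithium from 26 (geometry retained, lithium cis to the chain) | C/C([Li])=C/CCO[Si](c1ccccc1)(c1ccccc1)C(C)(C)C | intermediate
28 | hydroxy (Z)-enone: C2 ketone, C3(Me)=C4 with C2 and C5 cis, 6-OTBDPS, 16-OH, 13-OTIPS, C10 vinyl | C/C(=C/CCO[Si](c1ccccc1)(c1ccccc1)C(C)(C)C)C(=O)[C@@H]1[C@H]([C@H](C)CO)[C@H](O[Si](C(C)C)(C(C)C)C(C)C)C=C(C)[C@@H]1C=C | intermediate
29 | (2R)-allylic alcohol diol | C/C(=C/CCO[Si](c1ccccc1)(c1ccccc1)C(C)(C)C)[C@H](O)[C@@H]1[C@H]([C@H](C)CO)[C@H](O[Si](C(C)C)(C(C)C)C(C)C)C=C(C)[C@@H]1C=C | intermediate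
30 | erythro epoxy diol (C3–C4 epoxide, 2-OH, 16-OH, C10 vinyl) | CC(C)(C)[Si](OCC[C@@H]1O[C@]1(C)[C@H](O)[C@@H]2[C@H]([C@H](C)CO)[C@H](O[Si](C(C)C)(C(C)C)C(C)C)C=C(C)[C@@H]2C=C)(c3ccccc3)c4ccccc4 | intermediate
31 | but-3-en-2-one (methyl vinyl ketone) | C=CC(C)=O | starting material
32 | epoxy diol (E)-enone, precursor of the key step | CC(C)(C)[Si](OCC[C@@H]1O[C@]1(C)[C@H](O)[C@@H]2[C@H]([C@H](C)CO)[C@H](O[Si](C(C)C)(C(C)C)C(C)C)C=C(C)[C@@H]2/C=C/C(C)=O)(c3ccccc3)c4ccccc4 | intermediate
33 | oxepane enone (oxepane closed, 2-OH and 4-OH free, enone intact) | O[C@@H]1[C@@H]2[C@@H]([C@H](O[Si](C(C)C)(C(C)C)C(C)C)C=C(C)[C@@H]2/C=C/C(C)=O)[C@H](C)CO[C@]1(C)[C@@H](O)CCO[Si](c3ccccc3)(c4ccccc4)C(C)(C)C | intermediate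
34 | ring A–oxolane–oxepane tricycle (4-OH, C9 acetonyl, 6-OTBDPS, 13-OTIPS) | CC(=O)C[C@H]1O[C@@H]2[C@@H]3[C@@H]([C@H](O[Si](C(C)C)(C(C)C)C(C)C)C=C(C)[C@@H]31)[C@H](C)CO[C@]2(C)[C@@H](O)CCO[Si](c4ccccc4)(c5ccccc5)C(C)(C)C | intermediate
35 | tricyclic 4,6-diol methyl ketone | CC(=O)C[C@H]1O[C@@H]2[C@@H]3[C@@H]([C@H](O[Si](C(C)C)(C(C)C)C(C)C)C=C(C)[C@@H]31)[C@H](C)CO[C@]2(C)[C@@H](O)CCO | intermediate
36 | tricyclic keto aldehyde (4-OH, C6 aldehyde) | CC(=O)C[C@H]1O[C@@H]2[C@@H]3[C@@H]([C@H](O[Si](C(C)C)(C(C)C)C(C)C)C=C(C)[C@@H]31)[C@H](C)CO[C@]2(C)[C@@H](O)CC=O | intermediate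
37 | tetracyclic 4,6,7-triol 13-O-TIPS ether | O[C@H]1C[C@H](O)[C@@](C)(O)C[C@H]2O[C@@H]3[C@@H]4[C@@H]([C@H](O[Si](C(C)C)(C(C)C)C(C)C)C=C(C)[C@@H]42)[C@H](C)CO[C@]13C | intermediate
38 | 4,6-diacetate 7-ol 13-O-TIPS ether | CC(=O)O[C@H]1C[C@H](OC(C)=O)[C@@](C)(O)C[C@H]2O[C@@H]3[C@@H]4[C@@H]([C@H](O[Si](C(C)C)(C(C)C)C(C)C)C=C(C)[C@@H]42)[C@H](C)CO[C@]13C | intermediate
39 | 4,6-diacetate 7,13-diol | CC(=O)O[C@H]1C[C@H](OC(C)=O)[C@@](C)(O)C[C@H]2O[C@@H]3[C@@H]4[C@@H]([C@H](O)C=C(C)[C@@H]42)[C@H](C)CO[C@]13C | intermediate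
40 | CNP0212231.3, (1S,2R,3R,4S,6S,7S,9R,10R,14S,15S)-4,6-diacetoxy-7-hydroxy tetracyclic enone | CC(=O)O[C@H]1C[C@H](OC(C)=O)[C@@](C)(O)C[C@H]2O[C@@H]3[C@@H]4[C@@H](C(=O)C=C(C)[C@@H]42)[C@H](C)CO[C@]13C | target

**Step count and risks**

Total: 24 steps. Longest linear sequence: 22 steps (from 1: steps 1–11 and 14–24); the vinyl iodide 26 takes 2 steps (12 and 13).

Steps most likely to fail:

1. Step 21 (pinacol closure). The ketyl may add with poor facial control at C6 and C7, or simple reduction of the aldehyde may outrun closure of the nine-membered ring. The fallback leaves 36 and builds the two carbinols after ring closure, under control of the C4 hydroxyl.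
 - Double Wittig methylenation of 36 (Ph3P=CH2, THF) should give the bis-methylene compound F1.
 - Ring-closing metathesis with the second-generation Grubbs catalyst RuCl2(=CHPh)(H2IMes)(PCy3) in dilute CH2Cl2 should close the (Z)-C6=C7 oxonene F2.
 - VO(acac)2/t-BuOOH epoxidation directed by the homoallylic C4 hydroxyl should deliver oxygen to the ring face of O4, which is also the face of the final C7 hydroxyl, to give the epoxy alcohol F3.
 - Hydroxide (KOH, DMSO–H2O, heat) should open the epoxide at the less substituted C6 with inversion.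
 - This rejoins the route at triol 37.

2. Step 6 (tethered cycloaddition). The tether ester may resist the s-cis geometry that the transition state needs, so that the cycloaddition is slow and desilylation of the diene or exo closure to the trans-fused lactone competes. The fallback sets out from 7 and replaces the ester tether by an acetal tether with a cis-locked dienophile.
 - Acid-catalysed acetalisation of 7 with 5-hydroxyfuran-2(5H)-one (OC1OC(=O)C=C1; TsOH cat., benzene, water removal) gives the 5-alkoxyfuranone F4 as interconverting acetal epimers.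
 - TBSOTf/Et3N gives the silyl dienol ether F5, which on heating should cyclise to the cycloadduct F6 with the butenolide endo and on the C16 face; only the acetal epimer that can reach this geometry reacts, and the other is recycled by acid equilibration.
 - Saegusa–Ito oxidation (Pd(OAc)2) gives the enone F7.
 - Mild aqueous acid hydrolyses the acyloxy acetal to the lactol acid F8, and TEMPO/PhI(OAc)2 oxidises the lactol to the δ-lactone.
 - This rejoins the route at 13.

3. Step 16 (directed epoxidation). The 1,3-allylic strain of the cis C5 methylene may erode the erythro preference, so that oxygen is delivered to both alkene faces. The fallback sets out from 28 and reaches the same epoxy alcohol through the threo series.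
 - Reduction of 28 with the CBS catalyst (enantiomer chosen for the C2 epimer of 29) and catecholborane gives the (2S)-allylic alcohol F9.
 - Ti(OiPr)4/t-BuOOH epoxidation, which is reliably threo-selective for allylic alcohols with a cis substituent, gives the threo epoxy diol F10 with the required C3/C4 configuration.
 - Dess–Martin periodinane oxidises both the C2 carbinol and the C16 alcohol to the epoxy keto aldehyde F11.
 - Zn(BH4)2 returns the aldehyde to the alcohol and reduces the ketone through the zinc chelate of carbonyl and epoxide oxygen to the erythro alcohol.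
 - This rejoins the route at 30.

Further compounds
F1 | step 21 | bis-methylene compound from 36 (C6=CH2 and C7(=CH2)CH3; 4-OH; 13-OTIPS) | CC(=C)C[C@H]1O[C@@H]2[C@@H]3[C@@H]([C@H](O[Si](C(C)C)(C(C)C)C(C)C)C=C(C)[C@@H]31)[C@H](C)CO[C@]2(C)[C@@H](O)CC=C
F2 | step 21 | (Z)-C6=C7 oxonene (4-OH; 13-OTIPS) | O[C@H]1C/C=C(C)\C[C@H]2O[C@@H]3[C@@H]4[C@@H]([C@H](O[Si](C(C)C)(C(C)C)C(C)C)C=C(C)[C@@H]42)[C@H](C)CO[C@]13C
F3 | step 21 | 6,7-epoxy 4-ol (epoxide oxygen cis to O4) | O[C@H]1C[C@H]5O[C@@]5(C)C[C@H]2O[C@@H]3[C@@H]4[C@@H]([C@H](O[Si](C(C)C)(C(C)C)C(C)C)C=C(C)[C@@H]42)[C@H](C)CO[C@]13C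
F4 | step 6 | 5-alkoxyfuran-2(5H)-one acetal of 7 (both acetal epimers) | C/C=C/C(=O)C[C@H](C)COC1OC(=O)C=C1
F5 | step 6 | (Z)-TBS dienol ether of F4 | C/C=C/C(O[Si](C)(C)C(C)(C)C)=C/[C@H](C)COC1OC(=O)C=C1
F6 | step 6 | acetal-tethered cycloadduct (ring A silyl enol ether; C2 acetal in a tetrahydropyran with O16; γ-lactone C9(=O)–O–C2) | C[C@@H]1CO[C@H]2OC(=O)[C@H]3[C@@H](C)C=C(O[Si](C)(C)C(C)(C)C)[C@@H]1[C@@H]23
F7 | step 6 | enone acetal lactone | C[C@@H]1CO[C@H]2OC(=O)[C@H]3C(C)=CC(=O)[C@@H]1[C@@H]23
F8 | step 6 | lactol acid (C2 lactol epimers; 9-CO2H) | C[C@@H]1COC(O)[C@@H]2[C@H]1C(=O)C=C(C)[C@@H]2C(=O)O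
F9 | step 16 | (2S)-allylic alcohol diol (C2 epimer of 29) | C/C(=C/CCO[Si](c1ccccc1)(c1ccccc1)C(C)(C)C)[C@@H](O)[C@@H]1[C@H]([C@H](C)CO)[C@H](O[Si](C(C)C)(C(C)C)C(C)C)C=C(C)[C@@H]1C=C
F10 | step 16 | threo epoxy diol (C2 epimer of 30) | CC(C)(C)[Si](OCC[C@@H]1O[C@]1(C)[C@@H](O)[C@@H]2[C@H]([C@H](C)CO)[C@H](O[Si](C(C)C)(C(C)C)C(C)C)C=C(C)[C@@H]2C=C)(c3ccccc3)c4ccccc4
F11 | step 16 | epoxy keto aldehyde (C2 ketone, C16 aldehyde) | CC(C)(C)[Si](OCC[C@@H]1O[C@]1(C)C(=O)[C@@H]2[C@H]([C@H](C)C=O)[C@H](O[Si](C(C)C)(C(C)C)C(C)C)C=C(C)[C@@H]2C=C)(c3ccccc3)c4ccccc4
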